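## Structural features

The target is a diester made of three parts: a central cyclobutane-1,3-dicarboxylate and two identical bicyclic amino alcohols bound through their C6 oxygens. The cyclobutane carries 4-hydroxyphenyl groups at C2 and C4 in the α-truxillate pattern: carboxyls mutually trans, aryls mutually trans, each carboxyl cis to one aryl. Each amino alcohol is a cis-fused octahydrocyclopenta[c]pyridine, in which an N-methylpiperidine (ring A: C1, N2, C3, C4, C4a, C7a) shares the C4a–C7a bond with a cyclopentane (ring B: C4a, C5, C6, C7, C7a). Five contiguous stereocentres run round the bicycle and read 4R,4aS,6R,7S,7aR: the C4 methyl lies on the concave side cis to C5, the fusion is cis, the C7 methyl is trans to C1 on the convex face, and the C6 oxygen is cis to the C7 methyl. The cyclobutane core is centrosymmetric and achiral, so all absolute configuration sits in the two bicyclic units, which must be homochiral. Fragile groups are the two hindered secondary esters, the epimerisable cyclobutane α-carbons, the free phenols and the two basic tertiary amines. The real difficulty is the dense stereo-array of the bicycle, above all the concave C4 methyl and the C6 oxygen cis to the C7 methyl, followed by a twofold esterification at a hindered carbinol. The key step uses the latent 1,5-dicarbonyl relation between rings B and A: C5 is α to a C6 ketone and C4a is β to C3 once C3 is a lactam carbonyl, so the C4a–C5 bond is a Michael bond that closes ring B onto a preformed ring A and generates C4 as an enolate carbon.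

## Logic of the disconnections

18 to 17: the two phenolic hydrogens are replaced by benzyl groups (two aryl O–CH2 bonds). Free phenols would compete as Mitsunobu pronucleophiles. The forward step must remove the benzyl groups by hydrogenolysis in the presence of two amines, two esters and the cyclobutane.

17 to 12 and 16: the two C6–O ester bonds are cut. This divides the molecule into its three natural parts, and the two amino alcohol units are identical, so one synthesis serves twice. Hydride reduction of a C6 ketone is expected to put the hydroxyl on the concave face, so 12 carries the C6 configuration opposite to that of 18. The forward esterification must therefore invert C6 twice in one operation, at a hindered secondary carbinol.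

16 to 14 to 13: the benzyl ethers are removed on paper, and then the two cyclobutane C–C bonds that join two molecules of 13 head to tail are cut. The whole core and its four stereocentres then come from one achiral C9 acid. The forward step relies on the antiparallel crystal packing of 13.

12 to 11: no skeletal bond is cut. C6 and C3 are raised to carbonyls, which exposes the 1,5-dicarbonyl pattern. The forward step needs hydride delivery to C6 from the convex face and lactam reduction that leaves C4 untouched.

11 to 10: the C4a–C5 bond is cut (key disconnection). Ring B and the centres C4a and C4 disappear. 10 keeps one controlled stereocentre (C7a) and an uncontrolled C7. The forward step needs the methyl-side enolate to cyclise, convex-face protonation at C4, and no loss of configuration at C7a.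

10 to 9: the C4=C4a double bond is cut (ring-closing metathesis), opening ring A to an acyclic diene. The forward step must form a trisubstituted alkene from a 1,1-disubstituted methacrylamide.

9 to 8: a methoxycarbonyl group is added at C7. It makes the nucleophile soft enough for allylic alkylation and is removed again without touching C7a.

8 to 6 and 7: the C7–C7a bond is cut. This is the only step that introduces absolute configuration. It needs branched regioselectivity with a fully substituted enolate and high enantioselectivity at C7a.

6 to 5 to 3 to 1 and 2: the carbonate C–O, the allylic C–O and the N–C1 bonds are cut in turn; symmetric 1 is desymmetrised by monosubstitution. The precursor design is tightened here: nitrogen enters already as the complete N-methyl methacrylamide. No N-protecting group is needed, and no free secondary amine ever sits four atoms from the methyl ketone, where it would close to a cyclic enamine or iminium ion.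

## Other disconnections considered

Alternative 1: The cut is at the two cyclobutane–aryl bonds (C2–aryl and C4–aryl) of the truxillate. It would replace steps 9 and 10 and does not concern the bicycle.
- Forward step: trans-N1,N3-di(quinolin-8-yl)cyclobutane-1,3-dicarboxamide A2 and two equivalents of 1-benzyloxy-4-iodobenzene A3 would react under Pd(OAc)2 and AgOAc to give the diarylated diamide A1. Cleavage of both auxiliaries would then lead to 16.
- In favour: the stereochemistry is reagent-controlled. Each aryl enters cis to the amide that directs it through a five-membered palladacycle, which is exactly the α pattern. The outcome does not depend on crystal packing, the aryl groups could be varied or made different, and the benzyl ethers arrive with A3.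
- Against: both ring CH2 groups are β to both amides. The second arylation must choose the C–H cis to the other amide rather than the second C–H cis to the first, and all-cis diarylation about one amide is a plausible competitor. Stoichiometric AgOAc is needed. Two hindered secondary amides must be cleaved next to epimerisable cyclobutane carbons.
- Comparison: structurally both plans reach 16. Mechanistically a directed C–H activation replaces a lattice-controlled [2+2] photodimerisation. In steps the alternative needs at least four (diamide, arylation, auxiliary removal in one or two steps) against two without metal. The alternative is the equal of the chosen plan in convergence and the better one in generality, because it would still work for an aryl acrylic acid whose crystals are photostable.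

Alternative 2: The cut is at C7a–C4a and C3–C4, so that rings B and A both arise from an acyclic oxazole.
- Forward step: heating 5-[3-(tert-butyldimethylsilyloxy)hept-5-en-2-yl]oxazole A5 would bring about an intramolecular oxazole–olefin Diels–Alder reaction. Loss of water from the oxygen-bridged adduct would give the pyridine (6S,7R)-6-(tert-butyldimethylsilyloxy)-4,7-dimethyl-6,7-dihydro-5H-cyclopenta[c]pyridine A4.
- In favour: two rings and two C–C bonds form in one reagent-free thermal step, which is better than step 7 on bonds and rings per step. The aromatic product is robust and has no base-sensitive centre. A later all-cis hydrogenation would place the hydrogens at C4, C4a and C7a on one face, so their relative configuration would be correct by construction. On that point it is the equal or the better of a kinetic protonation.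
- Against: the cycloaddition erases C4, C4a and C7a, which must be recreated by pyridine hydrogenation under facial control from the remote C6 and C7 substituents. To give the correct absolute sense, these two controller centres have to be opposite to those of 18 at C7 and concave at C6. C7 would then have to be epimerised through the C6 ketone and C6 reduced again. N-methylation is a separate step. An unactivated alkene requires high temperature. A5 already contains two stereocentres against one in 10.
- Comparison: structurally it postpones all ring-A stereochemistry, whereas the chosen plan sets C4a, C4 and C7 in the ring-forming step. Mechanistically it is pericyclic and insensitive to base, which is an advantage. In steps it needs about five operations from A4 to 12 (hydrogenation, N-methylation, desilylation, oxidation with epimerisation, reduction) against one from 11.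

Alternative 3: The cut is at C1–C7a, so that ring A closes last onto a preformed cyclopentenone.
- Forward step: one-electron oxidation (for example with a visible-light photoredox catalyst such as Ru(bpy)3Cl2) and desilylation of (4R)-2-methyl-4-{3-[methyl(trimethylsilylmethyl)amino]prop-1-en-2-yl}cyclopent-2-en-1-one A7 would give the N–CH2 radical. This would add 6-exo to C7a, and reduction and protonation of the α-keto radical would give the cis-fused amino ketone A6.
- In favour: nitrogen is carried at its final oxidation level with its methyl group, so no lactam reduction is needed; here it is better than the chosen plan. The conditions are neutral, so base-induced racemisation is not an issue. The tether enforces cis fusion and C7 is corrected by equilibration, as in the chosen plan; on these it is equal.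
- Against: the stereocentre of A7 (C4a) is doubly allylic and γ to the enone carbonyl, and so more exposed to isomerisation than C7a of 10. A 6-exo radical closure is slower than a 5-exo polar closure and competes with simple reduction. C4 is not set in the key step and would need a later convex-face hydrogenation of the exocyclic methylene, where an allylic amine can isomerise to an enamine. An enantioselective route to A7 is not obviously shorter than the six steps to 10.
- Comparison: structurally it builds ring A on ring B and creates two stereocentres (C7a, C7), against three fixed in step 7. Mechanistically it is a radical conjugate addition against a catalytic, fully atom-economic enolate addition. In steps it needs two from A6 to 12 (alkene hydrogenation, ketone reduction) against one from 11.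

Key step: step 7

Assumptions (remarks on the chemistry):
- Cyclopenta[c]pyridine numbering is used for the bicycle and for the corresponding atoms of its acyclic precursors.
- The (Sa,S,S) antipode of the phosphoramidite is taken to give the R configuration at the new allylic centre, following the usual facial sense of this ligand family. If a calibration run shows the opposite sense, the (Ra,R,R) ligand is used with no other change.
- The centre next to the ketone (C7) is carried as an epimer mixture in 8, 9 and 10, because step 7 equilibrates it.
- The relative configuration of 10, 11 and the α-truxillate core was re-derived from the target structure and found consistent with it.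

## Route

Step 1
Reactants: 1 (E)-1,4-dibromobut-2-ene; 2 N-methylmethacrylamide (N,2-dimethylprop-2-enamide)
Product: 3 (E)-N-(4-bromobut-2-en-1-yl)-N,2-dimethylprop-2-enamide
Conditions: NaH, THF, 0 °C; then added slowly to 1 (3 equiv), DMF, 0 °C to rt
Reagents that add atoms: none
Why: The sodium amidate of 2 displaces one allylic bromide by SN2 (N-alkylation of a secondary amide); excess 1 and inverse addition should suppress double substitution, and the E geometry is not touched.

Step 2
Reactants: 3 (E)-N-(4-bromobut-2-en-1-yl)-N,2-dimethylprop-2-enamide
Product: 5 (E)-N-(4-hydroxybut-2-en-1-yl)-N,2-dimethylprop-2-enamide, via allylic acetate 4 (not isolated)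
Conditions: KOAc, DMF, 50 °C; then K2CO3 (cat.), MeOH, rt
Reagents that add atoms: potassium acetate, CC(=O)[O-].[K+]
Why: Acetate substitutes the primary allylic bromide by SN2 and catalytic carbonate in methanol then transesterifies the acetate to the alcohol; the tertiary methacrylamide should be inert to both.

Step 3
Reactants: 5 (E)-N-(4-hydroxybut-2-en-1-yl)-N,2-dimethylprop-2-enamide
Product: 6 methyl (E)-4-[methyl(2-methylprop-2-enoyl)amino]but-2-en-1-yl carbonate
Conditions: ClCO2Me, pyridine, CH2Cl2, 0 °C
Reagents that add atoms: methyl chloroformate, COC(Cl)=O
Why: Acylation of a primary alcohol with a chloroformate gives the linear E allylic methyl carbonate, the standard electrophile for iridium-catalysed allylic substitution.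

Step 4
Reactants: 6 methyl (E)-4-[methyl(2-methylprop-2-enoyl)amino]but-2-en-1-yl carbonate; 7 methyl 2-methylacetoacetate
Product: 8 methyl (3R)-2-acetyl-2-methyl-3-{[methyl(2-methylprop-2-enoyl)amino]methyl}pent-4-enoate (both C2 epimers)
Conditions: [Ir(cod)Cl]2 (2 mol %), (Sa,S,S)-O,O'-(1,1'-binaphthyl-2,2'-diyl)-N,N-bis(1-phenylethyl)phosphoramidite (4 mol %), TBD (10 mol %), THF, rt
Reagents that add atoms: none
Why: Iridium-catalysed asymmetric allylic alkylation: the cyclometalated iridium–phosphoramidite complex ionises the carbonate, the released methoxide deprotonates 7, and the enolate attacks the substituted allyl terminus (branched selectivity typical of iridium), forming C7–C7a and setting C7a under catalyst control. The quaternary centre forms without control and is irrelevant because step 5 removes it.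

Step 5
Reactants: 8 methyl (3R)-2-acetyl-2-methyl-3-{[methyl(2-methylprop-2-enoyl)amino]methyl}pent-4-enoate
Product: 9 N-[(2R)-2-ethenyl-3-methyl-4-oxopentyl]-N,2-dimethylprop-2-enamide (both C3 epimers)
Conditions: LiCl, H2O, DMSO, 140 °C (trace BHT)
Reagents that add atoms: none
Why: Krapcho dealkoxycarbonylation: chloride dealkylates the methyl ester by SN2, the carboxylate loses CO2 and water protonates the enolate to leave the methyl ketone. C7a is not acidic, and an N,N-disubstituted methacrylamide is a poor Michael acceptor and reluctant to polymerise.

Step 6
Reactants: 9 N-[(2R)-2-ethenyl-3-methyl-4-oxopentyl]-N,2-dimethylprop-2-enamide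
Product: 10 (5R)-1,3-dimethyl-5-(3-oxobutan-2-yl)-5,6-dihydropyridin-2(1H)-one (both side-chain epimers)
Conditions: second-generation Grubbs catalyst, (H2IMes)(PCy3)Cl2Ru=CHPh (5 mol %), toluene (0.01 M), 80 °C
Reagents that add atoms: none
Why: Ring-closing metathesis between the vinyl group and the methacrylamide alkene closes ring A as the α-methyl unsaturated δ-lactam with loss of ethene; the ketone is a spectator and C7a is not involved.

Step 7
Reactants: 10 (5R)-1,3-dimethyl-5-(3-oxobutan-2-yl)-5,6-dihydropyridin-2(1H)-one
Product: 11 (4R,4aR,7S,7aR)-2,4,7-trimethylhexahydro-1H-cyclopenta[c]pyridine-3,6(2H,4H)-dione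
Conditions: KOtBu (0.2 equiv), THF/tBuOH (10:1), 0.02 M, 0 °C to rt; AcOH quench
Reagents that add atoms: none
Why: KOtBu reversibly forms both enolates of the methyl ketone; only the C5 (methyl-side) enolate can reach C4a, the β-carbon of the unsaturated lactam, and it adds there in an intramolecular Michael reaction to give the lactam enolate, which is protonated at C4 by tBuOH or by a second ketone. The closest known reaction type is the base-catalysed intramolecular Michael addition of a ketone enolate to an α,β-unsaturated lactam that delivers a cis-fused cyclopentane. Ring B closes in the 5-exo-trig mode (C5 to C4a, with C4 outside the new ring). C4a is controlled by the tether: the three-atom chain C7–C6–C5 anchored at C7a can only reach the face of C4a on which it hangs, so the fusion must be cis. C4 is controlled by kinetic protonation of the lactam enolate from the convex face, anti to the new C4a–C5 bond, which leaves the methyl on the concave side cis to C5; once the ring is closed the base rests as the far less basic ketone enolate, so the lactam α-position should not be reopened. C7 is under thermodynamic control next to the ketone and should settle with the methyl trans to C1 on the convex face, so both epimers of 10 converge. The step needs site selectivity (C5 enolate against C7 enolate and against γ-deprotonation at C7a, which would erode enantiomeric purity); the first is secured because the C7 enolate has only a three-membered closure open to it, the second by the much higher acidity of the ketone α-hydrogens, the catalytic amount of base and the low temperature, while high dilution holds back intermolecular aldol reactions.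

Step 8
Reactants: 11 (4R,4aR,7S,7aR)-2,4,7-trimethylhexahydro-1H-cyclopenta[c]pyridine-3,6(2H,4H)-dione
Product: 12 (4R,4aS,6S,7S,7aR)-2,4,7-trimethyloctahydro-1H-cyclopenta[c]pyridin-6-ol (6-epi-incarvilline)
Conditions: LiAlH4, THF, −78 to 0 °C, then reflux; H2O/aq. NaOH work-up
Reagents that add atoms: none
Why: Hydride should add to the cyclopentanone at low temperature from the convex face, because ring A and the C4 methyl screen the concave face; this places the C6 hydroxyl on the concave side, trans to the C7 methyl. At reflux the same reagent reduces the N-methyl lactam to the tertiary amine (lactam reduction) without touching C4.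

Step 9
Reactants: 13 p-coumaric acid ((E)-4-hydroxycinnamic acid), two molecules
Product: 14 4,4'-dihydroxy-α-truxillic acid ((1α,2α,3β,4β)-2,4-bis(4-hydroxyphenyl)cyclobutane-1,3-dicarboxylic acid)
Conditions: hν (λ > 300 nm), powdered crystals suspended in hexane, rt
Reagents that add atoms: none
Why: Topochemical head-to-tail [2+2] photodimerisation: in the crystal the acids stack antiparallel with the double bonds within reacting distance, so the centrosymmetric α dimer should form with all four cyclobutane centres fixed by the lattice.

Step 10
Reactants: 14 4,4'-dihydroxy-α-truxillic acid
Product: 16 4,4'-bis(benzyloxy)-α-truxillic acid, via tetrabenzyl derivative 15 (not isolated)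
Conditions: BnBr, K2CO3, DMF, 60 °C; then LiOH, THF/MeOH/H2O, 40 °C; aq. HCl
Reagents that add atoms: benzyl bromide, BrCc1ccccc1
Why: Exhaustive O-benzylation (Williamson etherification and carboxylate alkylation) followed by saponification of the two benzyl esters leaves only the phenols protected; mild hydroxide should not epimerise the cyclobutane, whose exocyclic enolate is disfavoured.

Step 11
Reactants: 12 6-epi-incarvilline (slightly more than two equivalents); 16 4,4'-bis(benzyloxy)-α-truxillic acid
Product: 17 bis[(4R,4aS,6R,7S,7aR)-2,4,7-trimethyloctahydro-1H-cyclopenta[c]pyridin-6-yl] 4,4'-bis(benzyloxy)-α-truxillate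
Conditions: PPh3, DIAD, THF, 0 °C to rt
Reagents that add atoms: none
Why: Twofold Mitsunobu esterification: each C6 hydroxyl is activated as its alkoxyphosphonium ion and displaced by a carboxylate of 16 with SN2 inversion, which moves the oxygen to the convex face cis to the C7 methyl. The masked phenols cannot be alkylated, and any unit of the minor enantiomer ends up in a separable diastereomeric diester.

Step 12
Reactants: 17 bis(benzyl ether) of the target
Product: 18 bis[(4R,4aS,6R,7S,7aR)-2,4,7-trimethyloctahydro-1H-cyclopenta[c]pyridin-6-yl] 4,4'-dihydroxy-α-truxillate (target)
Conditions: H2 (1 atm), Pd(OH)2/C, MeOH/EtOAc, AcOH, rt; aq. NaHCO3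
Reagents that add atoms: none
Why: Hydrogenolysis of the two aryl benzyl ethers; acetic acid protonates the tertiary amines so that they should not poison the catalyst, and the esters and the cyclobutane should be inert.

## Compound list

1 | (E)-1,4-dibromobut-2-ene | BrC/C=C/CBr | starting material
2 | N-methylmethacrylamide (N,2-dimethylprop-2-enamide) | C=C(C)C(=O)NC | starting material
3 | (E)-N-(4-bromobut-2-en-1-yl)-N,2-dimethylprop-2-enamide | C=C(C)C(=O)N(C)C/C=C/CBr | intermediate
4 | (E)-4-[methyl(2-methylprop-2-enoyl)amino]but-2-en-1-yl acetate | C=C(C)C(=O)N(C)C/C=C/COC(C)=O | intermediate (not isolated)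
5 | (E)-N-(4-hydroxybut-2-en-1-yl)-N,2-dimethylprop-2-enamide | C=C(C)C(=O)N(C)C/C=C/CO | intermediate
6 | methyl (E)-4-[methyl(2-methylprop-2-enoyl)amino]but-2-en-1-yl carbonate | C=C(C)C(=O)N(C)C/C=C/COC(=O)OC | intermediate
7 | methyl 2-methylacetoacetate | COC(=O)C(C)C(C)=O | starting material
8 | methyl (3R)-2-acetyl-2-methyl-3-{[methyl(2-methylprop-2-enoyl)amino]methyl}pent-4-enoate (both C2 epimers) | COC(=O)C(C)(C(C)=O)[C@@H](C=C)CN(C)C(=O)C(C)=C | intermediate
9 | N-[(2R)-2-ethenyl-3-methyl-4-oxopentyl]-N,2-dimethylprop-2-enamide (both C3 epimers) | CC(=O)C(C)[C@@H](C=C)CN(C)C(=O)C(C)=C | intermediate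
10 | (5R)-1,3-dimethyl-5-(3-oxobutan-2-yl)-5,6-dihydropyridin-2(1H)-one (both side-chain epimers) | CC(=O)C(C)[C@@H]1CN(C)C(=O)C(C)=C1 | intermediate
11 | (4R,4aR,7S,7aR)-2,4,7-trimethylhexahydro-1H-cyclopenta[c]pyridine-3,6(2H,4H)-dione; cis-fused, C4 methyl cis to C5, C7 methyl trans to C1 | C[C@H]1[C@@H]2CN(C)C(=O)[C@H](C)[C@@H]2CC1=O | intermediate
12 | (4R,4aS,6S,7S,7aR)-2,4,7-trimethyloctahydro-1H-cyclopenta[c]pyridin-6-ol (6-epi-incarvilline; hydroxyl trans to the C7 methyl) | C[C@H]1[C@@H]2CN(C)C[C@H](C)[C@@H]2C[C@@H]1O | intermediate
13 | p-coumaric acid | OC(=O)/C=C/c1ccc(O)cc1 | starting material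
14 | 4,4'-dihydroxy-α-truxillic acid | OC(=O)[C@H]1[C@H](c2ccc(O)cc2)[C@H](C(=O)O)[C@H]1c1ccc(O)cc1 | intermediate
15 | dibenzyl 4,4'-bis(benzyloxy)-α-truxillate | O=C(OCc1ccccc1)[C@H]1[C@H](c2ccc(OCc3ccccc3)cc2)[C@H](C(=O)OCc2ccccc2)[C@H]1c1ccc(OCc2ccccc2)cc1 | intermediate (not isolated)
16 | 4,4'-bis(benzyloxy)-α-truxillic acid | OC(=O)[C@H]1[C@H](c2ccc(OCc3ccccc3)cc2)[C@H](C(=O)O)[C@H]1c1ccc(OCc2ccccc2)cc1 | intermediate
17 | bis[(4R,4aS,6R,7S,7aR)-2,4,7-trimethyloctahydro-1H-cyclopenta[c]pyridin-6-yl] 4,4'-bis(benzyloxy)-α-truxillate | C[C@H]1[C@@H]2CN(C)C[C@H](C)[C@@H]2C[C@H]1OC(=O)[C@H]1[C@H](c2ccc(OCc3ccccc3)cc2)[C@H](C(=O)O[C@@H]2C[C@@H]3[C@@H](CN(C)C[C@@H]3C)[C@@H]2C)[C@H]1c1ccc(OCc2ccccc2)cc1 | intermediate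
18 | bis[(4R,4aS,6R,7S,7aR)-2,4,7-trimethyloctahydro-1H-cyclopenta[c]pyridin-6-yl] 4,4'-dihydroxy-α-truxillate | C[C@H]1[C@@H]2CN(C)C[C@H](C)[C@@H]2C[C@H]1OC(=O)[C@H]1[C@H](c2ccc(O)cc2)[C@H](C(=O)O[C@@H]2C[C@@H]3[C@@H](CN(C)C[C@@H]3C)[C@@H]2C)[C@H]1c1ccc(O)cc1 | target

## Step count and least certain steps

Total step count: 12. Longest linear sequence: 10 steps (steps 1 to 8, then 11 and 12); the acid partner needs 2 steps (9 and 10).

Step 7 (key step). The most likely failures are loss of configurational integrity at C7a through γ-deprotonation of the unsaturated lactam before ring closure, incomplete facial control in the protonation at C4, and intermolecular aldol condensation of the cyclopentanone once formed. All three stem from running an enolate equilibrium on a substrate with several acidic sites. The fallback sets out from 10 and replaces the basic enolate by a neutral nucleophile under Lewis acid activation. Kinetic enolisation of the methyl group with LiN(iPr)2 and Me3SiCl at −78 °C would give (5R)-1,3-dimethyl-5-[3-(trimethylsilyloxy)but-3-en-2-yl]-5,6-dihydropyridin-2(1H)-one F1. TiCl4 in CH2Cl2 at −78 °C would then promote an intramolecular Mukaiyama–Michael addition onto the coordinated lactam. Aqueous work-up would protonate C4 from the convex face and give 11 together with its C7 epimer, (4R,4aR,7R,7aR)-2,4,7-trimethylhexahydro-1H-cyclopenta[c]pyridine-3,6(2H,4H)-dione F2. Brief treatment with K2CO3 in MeOH, which reaches only the ketone α-position, would bring F2 back to 11.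

Step 4. The most likely failure is erosion of branched-to-linear selectivity or of enantioselectivity, because the nucleophile is a fully substituted enolate and the allyl unit carries an amidomethyl rather than an aryl substituent. The fallback sets out from 6 and uses the unhindered methyl acetoacetate under the same iridium catalysis, the best-precedented regime, to give methyl (3R)-2-acetyl-3-{[methyl(2-methylprop-2-enoyl)amino]methyl}pent-4-enoate F3. C-methylation with MeI and K2CO3 in acetone then returns to the route at 8.

Step 5. The most likely failure is slow dealkylation at the congested quaternary centre, which would force temperatures at which the diene oligomerises or adventitious hydroxide causes retro-Claisen deacetylation. The fallback sets out from 6 and changes the ester cleavage from nucleophilic to acidolytic. tert-Butyl 2-methylacetoacetate in the iridium step would give tert-butyl (3R)-2-acetyl-2-methyl-3-{[methyl(2-methylprop-2-enoyl)amino]methyl}pent-4-enoate F4. Trifluoroacetic acid in CH2Cl2 at rt followed by gentle warming would cleave the ester and decarboxylate the β-keto acid, returning to the route at 9.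

Step 8. The most likely failure is incomplete facial selectivity at C6, because the C7 methyl stands on the convex face that the hydride must use; epimerisation next to the ketone in the hot basic mixture is a second possibility. The fallback sets out from 11 and separates the two reductions. NaBH4 in MeOH at −40 °C would give (4R,4aR,6S,7S,7aR)-6-hydroxy-2,4,7-trimethyloctahydro-3H-cyclopenta[c]pyridin-3-one F5, which can be purified and its C6 configuration secured while the lactam is still in place. LiAlH4 in refluxing THF would then reduce the lactam, returning to the route at 12.

Step 11. The most likely failure is incomplete second esterification, with elimination or retention pathways, because the carbinol is flanked by the C7 methyl and the diacid is bulky and only moderately acidic. The fallback sets out from 12 and separates inversion from coupling. Mitsunobu reaction with the small, more acidic 4-nitrobenzoic acid would give (4R,4aS,6R,7S,7aR)-2,4,7-trimethyloctahydro-1H-cyclopenta[c]pyridin-6-yl 4-nitrobenzoate F6. Methanolysis with K2CO3 in MeOH would give the C6-inverted alcohol (4R,4aS,6R,7S,7aR)-2,4,7-trimethyloctahydro-1H-cyclopenta[c]pyridin-6-ol F7 (incarvilline). Acylation of F7 with 16 using EDC·HCl and DMAP, with retention at C6, returns to the route at 17.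

## Further compounds

F1 | step 7 | (5R)-1,3-dimethyl-5-[3-(trimethylsilyloxy)but-3-en-2-yl]-5,6-dihydropyridin-2(1H)-one (side-chain epimers) | C=C(O[Si](C)(C)C)C(C)[C@@H]1CN(C)C(=O)C(C)=C1
F2 | step 7 | (4R,4aR,7R,7aR)-2,4,7-trimethylhexahydro-1H-cyclopenta[c]pyridine-3,6(2H,4H)-dione (C7 epimer of 11) | C[C@@H]1[C@@H]2CN(C)C(=O)[C@H](C)[C@@H]2CC1=O
F3 | step 4 | methyl (3R)-2-acetyl-3-{[methyl(2-methylprop-2-enoyl)amino]methyl}pent-4-enoate (C2 epimers) | COC(=O)C(C(C)=O)[C@@H](C=C)CN(C)C(=O)C(C)=C
F4 | step 5 | tert-butyl (3R)-2-acetyl-2-methyl-3-{[methyl(2-methylprop-2-enoyl)amino]methyl}pent-4-enoate (C2 epimers) | CC(C)(C)OC(=O)C(C)(C(C)=O)[C@@H](C=C)CN(C)C(=O)C(C)=C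
F5 | step 8 | (4R,4aR,6S,7S,7aR)-6-hydroxy-2,4,7-trimethyloctahydro-3H-cyclopenta[c]pyridin-3-one | C[C@H]1[C@@H]2CN(C)C(=O)[C@H](C)[C@@H]2C[C@@H]1O
F6 | step 11 | (4R,4aS,6R,7S,7aR)-2,4,7-trimethyloctahydro-1H-cyclopenta[c]pyridin-6-yl 4-nitrobenzoate | C[C@H]1[C@@H]2CN(C)C[C@H](C)[C@@H]2C[C@H]1OC(=O)c1ccc(cc1)[N+](=O)[O-]
F7 | step 11 | (4R,4aS,6R,7S,7aR)-2,4,7-trimethyloctahydro-1H-cyclopenta[c]pyridin-6-ol (incarvilline) | C[C@H]1[C@@H]2CN(C)C[C@H](C)[C@@H]2C[C@H]1O
A1 | alternative 1 | (1α,2α,3β,4β)-2,4-bis[4-(benzyloxy)phenyl]-N1,N3-di(quinolin-8-yl)cyclobutane-1,3-dicarboxamide | O=C(Nc1cccc2cccnc12)[C@H]1[C@H](c2ccc(OCc3ccccc3)cc2)[C@H](C(=O)Nc2cccc3cccnc23)[C@H]1c1ccc(OCc2ccccc2)cc1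
A2 | alternative 1 | trans-N1,N3-di(quinolin-8-yl)cyclobutane-1,3-dicarboxamide | O=C(Nc1cccc2cccnc12)[C@H]1C[C@H](C(=O)Nc2cccc3cccnc23)C1
A3 | alternative 1 | 1-benzyloxy-4-iodobenzene | Ic1ccc(OCc2ccccc2)cc1
A4 | alternative 2 | (6S,7R)-6-(tert-butyldimethylsilyloxy)-4,7-dimethyl-6,7-dihydro-5H-cyclopenta[c]pyridine (6,7-cis) | C[C@@H]1c2cncc(C)c2C[C@@H]1O[Si](C)(C)C(C)(C)C
A5 | alternative 2 | 5-[3-(tert-butyldimethylsilyloxy)hept-5-en-2-yl]oxazole (configuration leading to 6,7-cis A4) | C[C@H](c1cnco1)[C@@H](O[Si](C)(C)C(C)(C)C)C/C=C/C
A6 | alternative 3 | cis-fused 2,7-dimethyl-4-methylene-octahydrocyclopenta[c]pyridin-6-one | C[C@H]1[C@@H]2CN(C)CC(=C)[C@@H]2CC1=O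
A7 | alternative 3 | (4R)-2-methyl-4-{3-[methyl(trimethylsilylmethyl)amino]prop-1-en-2-yl}cyclopent-2-en-1-one | C=C(CN(C)C[Si](C)(C)C)[C@@H]1CC(=O)C(C)=C1
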